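**Retrosynthetic overview**
- The free phenol of ring B is unmasked last by desilylation of a triisopropylsilyl (TIPS) ether.
- The dioxane ring is the only ring formed (both benzene rings are bought). It is closed late by intramolecular copper-catalysed aryl C–O coupling of the C7 hydroxyl onto an aryl bromide of ring A; no bond at a stereocentre is broken, so the threo (7R,8R) alcohol gives the trans (2R,3R) dioxane.
- The C9 methyl group comes from the acyl carbon of an aldol adduct (CH2OH, then CH2OTs, then CH3).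
- The C7–C8 bond is made by an Evans syn-aldol between the boron enolate of an N-(aryloxyacetyl)oxazolidinone (ring A fragment) and TIPS-protected syringaldehyde (ring B fragment); this sets both stereocentres.
- The ring A fragment comes from eugenol (ortho-bromination, O-alkylation with ethyl bromoacetate, acylation of (S)-4-benzyloxazolidin-2-one); the ring B fragment comes from syringaldehyde.

Assumption: the SMILES is read as the trans-(2R,3R)-benzodioxane (neolignan numbering 7R,8R), with aryl and methyl on opposite faces of the dioxane ring.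

**Route**

Step 1
Reactants: 1 eugenol (4-allyl-2-methoxyphenol)
Product: 2 4-allyl-2-bromo-6-methoxyphenol (6-bromoeugenol)
Conditions: NBS (1.0 equiv), iPr2NH (10 mol%), CH2Cl2, 0 °C, dark
Reagents that add atoms: N-bromosuccinimide, O=C1CCC(=O)N1Br
Why: Amine-catalysed electrophilic aromatic bromination goes to the only free position ortho to the phenol (para is blocked by the allyl group) much faster than NBS attacks the isolated alkene.

Step 2
Reactants: 2 4-allyl-2-bromo-6-methoxyphenol; 3 ethyl bromoacetate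
Product: 4 ethyl 2-(4-allyl-2-bromo-6-methoxyphenoxy)acetate
Conditions: K2CO3, acetone, reflux
Reagents that add atoms: none
Why: Williamson ether synthesis, the phenoxide displacing bromide from the activated α-bromo ester by SN2.

Step 3
Reactants: 4 ethyl 2-(4-allyl-2-bromo-6-methoxyphenoxy)acetate
Product: 5 2-(4-allyl-2-bromo-6-methoxyphenoxy)acetic acid
Conditions: LiOH·H2O, THF/H2O (3:1), rt; then 1 M HCl
Reagents that add atoms: lithium hydroxide (aqueous), [Li+].[OH-]
Why: Ester saponification; the aryl ether, aryl bromide and alkene are inert to hydroxide at room temperature.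

Step 4
Reactants: 5 2-(4-allyl-2-bromo-6-methoxyphenoxy)acetic acid; 6 (S)-4-benzyl-1,3-oxazolidin-2-one
Product: 8 (S)-3-[2-(4-allyl-2-bromo-6-methoxyphenoxy)acetyl]-4-benzyl-1,3-oxazolidin-2-one, via pivalic mixed anhydride 7 (not isolated)
Conditions: PivCl, Et3N, THF, −20 °C; then LiCl, 6, −20 °C → rt
Reagents that add atoms: pivaloyl chloride, CC(C)(C)C(Cl)=O (its acyl group is carried in 7 only)
Why: N-acylation of the oxazolidinone through the mixed anhydride, which is attacked at the less hindered aryloxyacetyl carbonyl.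

Step 5
Reactants: 9 syringaldehyde (4-hydroxy-3,5-dimethoxybenzaldehyde)
Product: 10 3,5-dimethoxy-4-[(triisopropylsilyl)oxy]benzaldehyde
Conditions: TIPSCl, imidazole, 4-(dimethylamino)pyridine (cat.), DMF, rt
Reagents that add atoms: chlorotriisopropylsilane, CC(C)[Si](Cl)(C(C)C)C(C)C
Why: Silylation of the acidic phenol gives a bulky silyl ether that tolerates boron enolates, hydrides and carbonate base and is later cleaved by fluoride without touching the alkene.

Step 6
Reactants: 8 (S)-3-[2-(4-allyl-2-bromo-6-methoxyphenoxy)acetyl]-4-benzyl-1,3-oxazolidin-2-one; 10 3,5-dimethoxy-4-[(triisopropylsilyl)oxy]benzaldehyde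
Product: 13 (S)-3-[(2S,3R)-2-(4-allyl-2-bromo-6-methoxyphenoxy)-3-hydroxy-3-{3,5-dimethoxy-4-[(triisopropylsilyl)oxy]phenyl}propanoyl]-4-benzyl-1,3-oxazolidin-2-one, via Z dibutylboron enolate 11 (not isolated), via dibutylboron aldolate 12 (not isolated)
Conditions: Bu2BOTf (1.2 equiv), iPr2NEt (1.4 equiv), CH2Cl2, −78 → 0 °C; 10, −78 → 0 °C; then pH 7 buffer, MeOH, 30% H2O2, 0 °C
Reagents that add atoms: dibutylboron triflate, CCCCB(CCCC)OS(=O)(=O)C(F)(F)F (its Bu2B unit is carried in 11 and 12 only)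
Why: Evans syn-aldol addition: the Z boron enolate reacts through a closed Zimmerman–Traxler chair with the auxiliary benzyl group shielding one enolate face, which sets C8 and C7 together as the syn (threo) pair, 7R,8R once the acyl carbon is reduced.

Step 7
Reactants: 13 the aldol adduct
Product: 14 (1R,2R)-2-(4-allyl-2-bromo-6-methoxyphenoxy)-1-{3,5-dimethoxy-4-[(triisopropylsilyl)oxy]phenyl}propane-1,3-diol
Conditions: LiBH4 (2 equiv), MeOH (2 equiv), THF, 0 °C
Reagents that add atoms: none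
Why: Reductive cleavage of the imide by borohydride gives the primary alcohol and releases the auxiliary without touching the aryl bromide, silyl ether, alkene or either stereocentre.

Step 8
Reactants: 14 the 1,3-diol
Product: 15 (2R,3R)-2-(4-allyl-2-bromo-6-methoxyphenoxy)-3-hydroxy-3-{3,5-dimethoxy-4-[(triisopropylsilyl)oxy]phenyl}propyl 4-methylbenzenesulfonate
Conditions: TsCl (1.15 equiv), Et3N, 4-(dimethylamino)pyridine (cat.), CH2Cl2, 0 °C
Reagents that add atoms: 4-toluenesulfonyl chloride, Cc1ccc(S(Cl)(=O)=O)cc1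
Why: Selective sulfonylation of the unhindered primary hydroxyl over the hindered secondary benzylic one.

Step 9
Reactants: 15 the primary tosylate
Product: 16 (1R,2R)-2-(4-allyl-2-bromo-6-methoxyphenoxy)-1-{3,5-dimethoxy-4-[(triisopropylsilyl)oxy]phenyl}propan-1-ol
Conditions: LiEt3BH (1 M in THF, 3.5 equiv), THF, 0 °C → rt
Reagents that add atoms: none
Why: SN2 displacement of the primary tosylate by hydride turns C9 into the methyl group; the aryl bromide and alkene are inert at this temperature.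

Step 10
Reactants: 16 the bromoaryl threo alcohol
Product: 17 (2R,3R)-7-allyl-2-{3,5-dimethoxy-4-[(triisopropylsilyl)oxy]phenyl}-5-methoxy-3-methyl-2,3-dihydro-1,4-benzodioxine
Conditions: CuI (copper monoiodide, 10 mol%), 3,4,7,8-tetramethyl-1,10-phenanthroline (20 mol%), Cs2CO3 (2 equiv), toluene (0.05 M), 110 °C
Reagents that add atoms: none
Why: Intramolecular Ullmann-type C–O coupling arylates the C7 alkoxide at the bromine-bearing carbon; no bond at C7 or C8 is broken, so the threo 7R,8R alcohol gives the trans 2R,3R dioxane with the correct ring A regiochemistry.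

Step 11
Reactants: 17 the TIPS-protected benzodioxane
Product: 18 4-[(2R,3R)-7-allyl-5-methoxy-3-methyl-2,3-dihydro-1,4-benzodioxin-2-yl]-2,6-dimethoxyphenol (target, CNP0116579.1)
Conditions: Bu4NF, AcOH (1:1), THF, 0 °C
Reagents that add atoms: none
Why: Fluoride-mediated desilylation of the aryl silyl ether; buffering with AcOH keeps the liberated phenoxide from opening the benzylic ether.

**Compound list**

1 | eugenol (4-allyl-2-methoxyphenol) | C=CCc1ccc(O)c(OC)c1 | starting material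
2 | 4-allyl-2-bromo-6-methoxyphenol | C=CCc1cc(Br)c(O)c(OC)c1 | intermediate
3 | ethyl bromoacetate | CCOC(=O)CBr | starting material
4 | ethyl 2-(4-allyl-2-bromo-6-methoxyphenoxy)acetate | C=CCc1cc(Br)c(OCC(=O)OCC)c(OC)c1 | intermediate
5 | 2-(4-allyl-2-bromo-6-methoxyphenoxy)acetic acid | C=CCc1cc(Br)c(OCC(=O)O)c(OC)c1 | intermediate
6 | (S)-4-benzyl-1,3-oxazolidin-2-one | O=C1N[C@@H](Cc2ccccc2)CO1 | starting material
7 | 2-(4-allyl-2-bromo-6-methoxyphenoxy)acetic pivalic anhydride | C=CCc1cc(Br)c(OCC(=O)OC(=O)C(C)(C)C)c(OC)c1 | intermediate (not isolated)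
8 | (S)-3-[2-(4-allyl-2-bromo-6-methoxyphenoxy)acetyl]-4-benzyl-1,3-oxazolidin-2-one | C=CCc1cc(Br)c(OCC(=O)N2C(=O)OC[C@@H]2Cc2ccccc2)c(OC)c1 | intermediate
9 | syringaldehyde (4-hydroxy-3,5-dimethoxybenzaldehyde) | O=Cc1cc(OC)c(O)c(OC)c1 | starting material
10 | 3,5-dimethoxy-4-[(triisopropylsilyl)oxy]benzaldehyde | O=Cc1cc(OC)c(O[Si](C(C)C)(C(C)C)C(C)C)c(OC)c1 | intermediate
11 | (S)-3-[(Z)-2-(4-allyl-2-bromo-6-methoxyphenoxy)-1-[(dibutylboranyl)oxy]ethenyl]-4-benzyl-1,3-oxazolidin-2-one (Z boron enolate of 8) | C=CCc1cc(Br)c(O/C=C(\OB(CCCC)CCCC)N2C(=O)OC[C@@H]2Cc2ccccc2)c(OC)c1 | intermediate (not isolated)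
12 | O-dibutylboryl aldolate of 13 (2S,3R; boron on the C3 oxygen) | CCCCB(CCCC)O[C@H](c1cc(OC)c(O[Si](C(C)C)(C(C)C)C(C)C)c(OC)c1)[C@@H](C(=O)N1C(=O)OC[C@@H]1Cc1ccccc1)Oc1c(Br)cc(CC=C)cc1OC | intermediate (not isolated)
13 | (S)-3-[(2S,3R)-2-(4-allyl-2-bromo-6-methoxyphenoxy)-3-hydroxy-3-{3,5-dimethoxy-4-[(triisopropylsilyl)oxy]phenyl}propanoyl]-4-benzyl-1,3-oxazolidin-2-one | O[C@H](c1cc(OC)c(O[Si](C(C)C)(C(C)C)C(C)C)c(OC)c1)[C@@H](C(=O)N1C(=O)OC[C@@H]1Cc1ccccc1)Oc1c(Br)cc(CC=C)cc1OC | intermediate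
14 | (1R,2R)-2-(4-allyl-2-bromo-6-methoxyphenoxy)-1-{3,5-dimethoxy-4-[(triisopropylsilyl)oxy]phenyl}propane-1,3-diol | O[C@H](c1cc(OC)c(O[Si](C(C)C)(C(C)C)C(C)C)c(OC)c1)[C@@H](CO)Oc1c(Br)cc(CC=C)cc1OC | intermediate
15 | (2R,3R)-2-(4-allyl-2-bromo-6-methoxyphenoxy)-3-hydroxy-3-{3,5-dimethoxy-4-[(triisopropylsilyl)oxy]phenyl}propyl 4-methylbenzenesulfonate | O[C@H](c1cc(OC)c(O[Si](C(C)C)(C(C)C)C(C)C)c(OC)c1)[C@@H](COS(=O)(=O)c1ccc(C)cc1)Oc1c(Br)cc(CC=C)cc1OC | intermediate
16 | (1R,2R)-2-(4-allyl-2-bromo-6-methoxyphenoxy)-1-{3,5-dimethoxy-4-[(triisopropylsilyl)oxy]phenyl}propan-1-ol | O[C@H](c1cc(OC)c(O[Si](C(C)C)(C(C)C)C(C)C)c(OC)c1)[C@@H](C)Oc1c(Br)cc(CC=C)cc1OC | intermediate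
17 | (2R,3R)-7-allyl-2-{3,5-dimethoxy-4-[(triisopropylsilyl)oxy]phenyl}-5-methoxy-3-methyl-2,3-dihydro-1,4-benzodioxine | C=CCc1cc(OC)c2c(c1)O[C@H](c1cc(OC)c(O[Si](C(C)C)(C(C)C)C(C)C)c(OC)c1)[C@@H](C)O2 | intermediate
18 | 4-[(2R,3R)-7-allyl-5-methoxy-3-methyl-2,3-dihydro-1,4-benzodioxin-2-yl]-2,6-dimethoxyphenol | C=CCc1cc(OC)c2c(c1)O[C@H](c1cc(OC)c(O)c(OC)c1)[C@@H](C)O2 | target

**Totals**

Total step count: 11. Longest linear sequence: 10 steps (eugenol 1 to target 18 through steps 1–4 and 6–11); the aldehyde branch adds one step (step 5).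

**Steps most likely to fail, with fallbacks**

Step 10 (copper-catalysed ring closure). The electron-rich aryl bromide and the hindered secondary benzylic alkoxide may couple sluggishly, and the silyl ether may partly fall off at 110 °C; any desilylated product is already the target and converges after step 11. The fallback sets out from 16 and comes back at 17. Miyaura borylation of 16 (bis(pinacolato)diboron, PdCl2(dppf), KOAc, 1,4-dioxane, 80 °C) gives the aryl pinacol boronate (1R,2R)-2-[4-allyl-2-methoxy-6-(4,4,5,5-tetramethyl-1,3,2-dioxaborolan-2-yl)phenoxy]-1-{3,5-dimethoxy-4-[(triisopropylsilyl)oxy]phenyl}propan-1-ol F1. NaBO3·4H2O in THF/H2O at rt oxidises the C–B bond to the phenol (1R,2R)-2-(4-allyl-2-hydroxy-6-methoxyphenoxy)-1-{3,5-dimethoxy-4-[(triisopropylsilyl)oxy]phenyl}propan-1-ol F2. Catalytic TsOH·H2O in CH2Cl2 at 0 °C then ionises the benzylic alcohol to the para-silyloxybenzyl cation, which the neighbouring phenol traps to give 17. The trans isomer is favoured because aryl and methyl both sit equatorial, and C8 is never touched.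

Step 6 (aldol). The bulky ortho-disubstituted aryloxy group may slow boron enolisation or lower the diastereoselectivity. The fallback sets out from 5 and comes back at 14. Acid 5 is coupled (EDC·HCl, 4-(dimethylamino)pyridine, CH2Cl2) with (S)-4-benzyl-1,3-thiazolidine-2-thione (S=C1N[C@@H](Cc2ccccc2)CS1) to the N-acyl thiazolidinethione (S)-3-[2-(4-allyl-2-bromo-6-methoxyphenoxy)acetyl]-4-benzyl-1,3-thiazolidine-2-thione F3. Its chlorotitanium enolate (TiCl4, iPr2NEt, N-methyl-2-pyrrolidinone, CH2Cl2, −78 °C) adds to aldehyde 10 to give the syn adduct of the same sense, (S)-3-[(2S,3R)-2-(4-allyl-2-bromo-6-methoxyphenoxy)-3-hydroxy-3-{3,5-dimethoxy-4-[(triisopropylsilyl)oxy]phenyl}propanoyl]-4-benzyl-1,3-thiazolidine-2-thione F4. NaBH4 in THF/EtOH at 0 °C cleaves the activated thioimide directly to diol 14.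

Step 1 (bromination). NBS may also attack the allyl alkene or over-brominate the ring. The fallback sets out from 1 and comes back at 2. Eugenol is treated with Br2 (2 equiv, CH2Cl2, 0 °C) so that the ring position ortho to the hydroxyl and the alkene are both brominated on purpose, giving racemic 2-bromo-4-(2,3-dibromopropyl)-6-methoxyphenol F5. Zn dust in EtOH/AcOH at rt then removes the vicinal dibromide by reductive elimination, which restores the allyl group and leaves the aryl bromide in place, to give 2.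

**Further compounds**

F1 | step 10 | (1R,2R)-2-[4-allyl-2-methoxy-6-(4,4,5,5-tetramethyl-1,3,2-dioxaborolan-2-yl)phenoxy]-1-{3,5-dimethoxy-4-[(triisopropylsilyl)oxy]phenyl}propan-1-ol | O[C@H](c1cc(OC)c(O[Si](C(C)C)(C(C)C)C(C)C)c(OC)c1)[C@@H](C)Oc1c(B2OC(C)(C)C(C)(C)O2)cc(CC=C)cc1OC
F2 | step 10 | (1R,2R)-2-(4-allyl-2-hydroxy-6-methoxyphenoxy)-1-{3,5-dimethoxy-4-[(triisopropylsilyl)oxy]phenyl}propan-1-ol | O[C@H](c1cc(OC)c(O[Si](C(C)C)(C(C)C)C(C)C)c(OC)c1)[C@@H](C)Oc1c(O)cc(CC=C)cc1OC
F3 | step 6 | (S)-3-[2-(4-allyl-2-bromo-6-methoxyphenoxy)acetyl]-4-benzyl-1,3-thiazolidine-2-thione | C=CCc1cc(Br)c(OCC(=O)N2C(=S)SC[C@@H]2Cc2ccccc2)c(OC)c1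
F4 | step 6 | (S)-3-[(2S,3R)-2-(4-allyl-2-bromo-6-methoxyphenoxy)-3-hydroxy-3-{3,5-dimethoxy-4-[(triisopropylsilyl)oxy]phenyl}propanoyl]-4-benzyl-1,3-thiazolidine-2-thione | O[C@H](c1cc(OC)c(O[Si](C(C)C)(C(C)C)C(C)C)c(OC)c1)[C@@H](C(=O)N1C(=S)SC[C@@H]1Cc1ccccc1)Oc1c(Br)cc(CC=C)cc1OC
F5 | step 1 | racemic 2-bromo-4-(2,3-dibromopropyl)-6-methoxyphenol | BrCC(Br)Cc1cc(Br)c(O)c(OC)c1
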